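## The problem

Dinorspiculoic acid A (34) is a trans-fused hexahydroindenone. A 2,5-dimethylcyclopentanone (C1, C2, C3, C3a, C7a; indene numbering throughout) shares the C3a–C7a bond with a cyclohexene that carries the C6=C7 double bond and the C7 methyl group. The six-membered ring holds two adjacent all-carbon quaternary stereocentres, C4 (ethyl, carboxyl) and C5 (ethyl, E-styryl), with the two ethyl groups cis. This pair cannot be corrected once made, and it has to carry the absolute configuration. C1 and C3 lie α to the ketone and settle into the all-trans arrangement under base. C3a and C7a are not epimerisable in the target and must be placed relative to C4/C5 by a bond-forming or reducing step. The styryl group does not survive dissolving metals, hydrogenation or ozone, and the γ,δ-unsaturated acid can lactonise onto either alkene under strong acid. The carboxyl carbon is neopentyl on both sides, so an ordinary ester cannot be saponified at the end; and the 1,4-related C2 and C7 carbonyl groups must not both be free ketones when one has to be enolised. The enabling feature is that the cyclopentanone is a formal [2+2+1] adduct: C3/C3a are an alkyne pair, C7a/C1 an alkene pair and C2 carbon monoxide. The C3a–C7a bond of that union is also the bond that closes the six-membered ring through the C4–C5–C6–C7 tether.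

## Retrosynthesis

**Last functional-group changes (34 ⇒ 33 ⇒ 32).** No skeletal bond is cut. The C2 ketone is written as a silyl-protected alcohol and the acid as a 2-(trimethylsilyl)ethyl ester. A free C2 ketone and a methyl ester would leave two enolisable ketones at the stage of 29 and an ester removable only by forcing SN2 dealkylation. 32 lacks the two functions of 34 that react with bases and nucleophiles. Forward, one fluoride treatment must remove both silicon-based groups, and a neutral oxidation must restore the ketone without touching C1 and C3.

**C7–CH3 bond (32 ⇒ 31 ⇒ 29 ⇒ 28 ⇒ 27).** The methyl–C7 bond is cut at enol triflate 31, which leads back to ketone 29, alcohol 28 and silyl ether 27. Adding a methyl nucleophile to 29 and dehydrating would leave the new double bond a choice between C6, C7a and the methyl carbon; enolisation of 29 has only one methylene to use. 27 has an sp3 C7 and no trisubstituted alkene, which is what permits the ozonolysis further back. Forward, deprotonation must occur at C6 and not at the ring-fusion carbon C7a.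

**Styryl double bond (27 ⇒ 26 ⇒ 24).** The Cα=Cβ bond of the styryl group is cut to the neopentyl aldehyde 26, and the formyl group is traced by ozonolysis to the E-propenyl group of 24. A styryl group present earlier would be reduced in the dissolving-metal step. A silyloxymethyl arm would cost three more steps and, once freed, would sit cis and 1,2 to the C4 ester, ready to close a γ-lactone. A propenyl group is inert to lithium in ammonia and is delivered by the sigmatropic step at no cost. 24 contains a single C=C bond. Forward, the olefination of a very hindered but non-enolisable aldehyde must be E-selective.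

**C3a–H and C3–H (24 ⇒ 23 ⇒ 22 ⇒ 20).** Undoing the C2 protection (24, 23) gives ketone 22, whose C3a–H and C3–H bonds are cut to the tetrasubstituted enone 20. Hydrogenation would add cis and also reduce the propenyl group; dissolving-metal reduction gives thermodynamically controlled β-protonation. 20 has two stereocentres fewer. Forward, protonation at C3a must occur trans to C7a–H.

**C3a–C7a, C1–C2 and C2–C3 (20 ⇒ 18).** The three bonds are cut together: 20 is the carbonylative union of the methylalkyne and the C7-propenyl group of the acyclic 1,7-enyne 18.

- Cuts of the five-membered ring alone (aldol or electrocyclic closures) or of the six-membered ring alone would leave the other carbocycle to be made separately and the quaternary pair to be built on a ring.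
- 18 is acyclic with three stereocentres; 20 has two rings and five stereocentres.
- Forward, the alkene must insert with one facial preference (C7a relative to C4/C5), the E-geometry must be carried into C1, and the C5 propenyl group must stay out.
- For the facial preference, the C7 oxygen is carried as a stereodefined silyl ether, not as a ketal. An equatorial silyloxy group next to the reacting alkene decides between the two chair-like arrangements of the forming ring. A ketal would place an oxygen 1,3-diaxial to a C5 substituent in both.
- The C5 propenyl is only 1,5 to the alkyne and could close nothing but a cyclobutane.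

**C4–C5 (18 ⇒ 17 ⇒ 14).** The bond between the two quaternary carbons is cut by an Ireland–Claisen transform: acid 17 (ester 18) comes from allylic ester 14. Making one quaternary centre next to an existing one by alkylation or conjugate addition would be an intermolecular attack at a neopentyl position with no reliable facial bias. The [3,3] shift is intramolecular, makes both centres at once and transfers the configuration of a secondary carbinol. 14 has no quaternary carbon; its stereochemical content is one carbinol centre, one trisubstituted alkene geometry and the remote C7 centre. Forward, the α-ethyl-α-propynyl ester must give one ketene acetal geometry and the shift must pass through a chair.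

**Ester and fragments (14 ⇒ 4 + 13; 13 ⇒ 12 ⇒ 10 ⇒ 9 ⇒ 7 ⇒ 6 ⇒ 5; 4 ⇒ 1 + 2).** The ester C–O bond is cut to acid 4 and allylic alcohol 13.

- 13 is dismantled at the ethyl–C5 bond (alkenyl iodide 12), across the alkene as H and I (propargylic alcohol 10), at the carbinol C–H (ynone 9), at the acetyl–alkyne bond (alkyne 7, alcohol 6) and at C6–C7 (enal 5).
- 4 is cut at the ethyl–C4 bond to 1 and 2.
- C7 stays a carbinol ether throughout, because a C7 ketone beside the C5 alkene of 13 would be a skipped enone prone to conjugation.
- What remains are three small commercial compounds and standard reagents.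
- Forward, two catalyst-controlled steps (5 → 6 and 9 → 10) and a directed trans-hydroalumination (10 → 12) fix the two carbinol centres and the alkene geometry.

## Roads not taken

**Alternative 1: reductive Nazarov cyclisation.** Only the ring-fusion bond C3a–C7a is cut. The Lewis acid complex of the cross-conjugated E,E-dienone A1 would close by conrotatory 4π electrocyclisation, and a hydride donor would intercept the oxyallyl cation to give the all-trans cyclopentanone A2. The cyclohexene would then be closed by ring-closing metathesis of the vinyl and isopropenyl arms.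

- Merits: conrotation of an E,E-dienone makes the trans relation of C3a and C7a a consequence of orbital symmetry. The styryl group is present from the start and never meets a reducing metal. The metathesis delivers the C7 methyl and the C6=C7 bond directly, so the C2/C7 ketone problem and the redox detour at C2 of the chosen route do not arise.
- Weak points: the sense of conrotation would have to be dictated by the acyclic quaternary C4, whose substituents differ little in size. A β-carbon with a quaternary neighbour slows the closure, and the cation sits beside groups prone to 1,2-shift or cation–olefin capture. The metathesis must choose the vinyl over the styryl group on the same carbon and form a trisubstituted alkene next to a quaternary centre. The quaternary pair must still be made first.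
- Comparison: after the quaternary pair this road is probably shorter, and it fixes the trans fusion more directly. The chosen plan sets against this a facial selectivity that rests on a cyclic, chair-like arrangement steered by a purpose-built equatorial substituent followed by a thermodynamic protonation, and the formation of both rings and three C–C bonds in one operation.

**Alternative 2: Diels–Alder reaction of diethylmaleic anhydride.** C5–C6 and C3a–C4 are cut. The 2-ethoxydiene A3, embedded in a protected trans-2,5-dimethylcyclopentanone, would add to 2,3-diethylmaleic anhydride A4 to give the tricyclic adduct A5.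

- Merits: it is the most convergent of the four roads. Both quaternary carbons arise in one step, and the cis relation of the two ethyl groups is guaranteed by the cyclic dienophile, which the chosen plan has to earn from a ketene acetal geometry. The enol ether returns the C7 carbonyl, and C7a can then be equilibrated to the trans fusion.
- Weak points: tetrasubstituted dialkylmaleic anhydrides are among the least reactive dienophiles, and the diene terminus C3a is part of a substituted ring, so forcing conditions and retro-addition are to be expected. The diene face must be chosen anti to the C3 methyl group. The two anhydride carbonyls, both neopentyl, must later be told apart. The absolute configuration needs an enantiopure diene or a chiral catalyst for a sluggish thermal process.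
- Comparison: this road is better in convergence and in the relative configuration of C4/C5. The chosen plan offers instead an intramolecular, sigmatropic construction of the congested bond and termini that are differentiated from the outset (carboxyl versus propenyl).

**Alternative 3: intramolecular Heck closure.** Only C5–C6 is cut. Zerovalent palladium would add oxidatively to the Z-alkenyl iodide A6; 6-exo carbopalladation of the trisubstituted C5 alkene and β-hydride elimination toward the benzylic methylene would give A7, the methyl ester of the target.

- Merits: the ring, the second quaternary centre and the E-styryl unit arise in one late step. β-Hydride elimination has only one direction because C5 becomes quaternary. The styrene is never exposed to reduction.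
- Weak points: migratory insertion must create a quaternary carbon directly beside an existing one, through a trisubstituted alkene. The alkene face is chosen only by the acyclic C4 centre and the alkene geometry. C4 itself must be set on a side chain of the cyclopentanone. The last step is the cleavage of a doubly neopentyl methyl ester.
- Comparison: this road has fewer protecting-group and redox steps at the end and a more direct styryl synthesis. The chosen plan sets against this that its C4–C5 bond is made sigmatropically, both centres together with chirality transfer, and that its key step forms bonds at carbons that are not quaternary.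

Key step: step 11

Remark: indene numbering of 34 (C1–C7a) is used for the corresponding atoms of all intermediates, including the acyclic ones.
Remark: the sense of induction in the catalyst-controlled steps 2 and 5 is assigned by analogy with the accepted facial models; the mirror-image catalyst is used if either proves opposite.
Remark: C2 of compounds 23–33 is carried as a mixture of epimers, because this centre is re-oxidised in step 22.

## Steps

Step 1
Reactants: 1 pent-3-ynoic acid; 2 iodoethane
Product: 4 (2RS)-2-ethylpent-3-ynoic acid, via dilithium enediolate 3 (not isolated)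
Conditions: LiN(i-Pr)2 (2.2 equiv), THF, −78 °C; then 2, DMPU, −78 → −20 °C; aq. HCl
Reagents that add atoms: none
Why: Dianion alkylation: the second equivalent of base removes the propargylic α-hydrogen and the enediolate should react with the primary iodide at the α-carbon. The α-centre is racemic and is erased at the enolate stage of step 9.

Step 2
Reactants: 5 (E)-but-2-enal
Product: 6 (4R,5E)-hept-5-en-1-yn-4-ol
Conditions: allenyl-B(pin), (R)-TRIP phosphoric acid (5 mol %), 4 Å MS, toluene, −20 °C; aqueous work-up
Reagents that add atoms: allenylboronic acid pinacol ester, C=C=CB1OC(C)(C)C(C)(C)O1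
Why: Chiral Brønsted acid-catalysed propargylation of an aldehyde: the phosphoric acid activates the allenylboronate in a closed six-membered SE2′ transition state and shields one aldehyde face, which should set the carbinol centre (the later C7) as R. Only 1,2-addition to the enal is expected.

Step 3
Reactants: 6 (4R,5E)-hept-5-en-1-yn-4-ol
Product: 7 triethyl{[(4R,5E)-hept-5-en-1-yn-4-yl]oxy}silane
Conditions: Et3SiCl, imidazole, CH2Cl2, 0 °C
Reagents that add atoms: chlorotriethylsilane, CC[Si](Cl)(CC)CC
Why: Standard silylation of a secondary alcohol. The triethylsilyl ether is chosen because it must later be removed beside a tert-butyldimethylsilyl ether and serves as the equatorial control group in step 11.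

Step 4
Reactants: 7 triethylsilyl ether of 6
Product: 9 (6R,7E)-6-[(triethylsilyl)oxy]non-7-en-3-yn-2-one, via lithium acetylide 8 (not isolated)
Conditions: n-BuLi, THF, −78 °C; MeC(O)N(OMe)Me, −78 → 0 °C; aq. NH4Cl
Reagents that add atoms: N-methoxy-N-methylacetamide, CC(=O)N(C)OC
Why: Acylation of a lithium acetylide with a Weinreb amide. The chelated tetrahedral intermediate prevents over-addition and keeps the base-sensitive ynone masked until work-up.

Step 5
Reactants: 9 ynone
Product: 10 (2R,6R,7E)-6-[(triethylsilyl)oxy]non-7-en-3-yn-2-ol
Conditions: Ru[(R,R)-TsDPEN](p-cymene) (preformed amido complex, 2 mol %), i-PrOH, 25 °C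
Reagents that add atoms: none
Why: Noyori asymmetric transfer hydrogenation of an alkynyl ketone: the ruthenium hydride delivers hydride and proton through a six-membered transition state to one ketone face, which should set the new carbinol centre as R independently of the remote C6 centre. Alkyne and alkene are not reduced.

Step 6
Reactants: 10 propargylic alcohol
Product: 12 (2R,3Z,6R,7E)-4-iodo-6-[(triethylsilyl)oxy]nona-3,7-dien-2-ol, via cyclic alkenylalanate 11 (not isolated)
Conditions: NaAlH2(OCH2CH2OMe)2, THF, 0 °C → rt; EtOAc; I2, THF, −78 → 0 °C
Reagents that add atoms: iodine, II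
Why: Hydroxyl-directed trans-hydroalumination of a propargylic alcohol: hydride is delivered intramolecularly to C3 and aluminium ends on C4 in the five-membered alanate 11. Iodine cleaves the C–Al bond with retention, so iodine and the carbinol carbon are cis (3Z).

Step 7
Reactants: 12 alkenyl iodide
Product: 13 (2R,3E,6R,7E)-4-ethyl-6-[(triethylsilyl)oxy]nona-3,7-dien-2-ol
Conditions: Et2Zn (3 equiv), PdCl2(dppf) (5 mol %), THF, 0 → 50 °C
Reagents that add atoms: diethylzinc, CC[Zn]CC
Why: Negishi coupling of an alkenyl iodide with a dialkylzinc proceeds with retention of alkene geometry, so the ethyl group ends cis to the carbinol carbon. The wide-bite-angle ligand favours reductive elimination over β-hydride elimination, and the hydroxyl is carried as its zinc alkoxide.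

Step 8
Reactants: 4 (2RS)-2-ethylpent-3-ynoic acid; 13 allylic alcohol
Product: 14 (2R,3E,6R,7E)-4-ethyl-6-[(triethylsilyl)oxy]nona-3,7-dien-2-yl (2RS)-2-ethylpent-3-ynoate
Conditions: DCC, DMAP (0.1 equiv), CH2Cl2, 0 °C
Reagents that add atoms: none
Why: Steglich esterification at low temperature joins the fragments by acyl transfer, so the carbinol centre is retained. The acyl α-centre is a 1:1 mixture that is planarised in step 9.

Step 9
Reactants: 14 allylic ester
Product: 17 (2R,3S,5R,6E)-2,3-diethyl-3-[(1E)-prop-1-en-1-yl]-2-(prop-1-yn-1-yl)-5-[(triethylsilyl)oxy]oct-6-enoic acid, via silyl ketene acetal 15 (not isolated), via trimethylsilyl ester 16 (not isolated)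
Conditions: LiN(i-Pr)2, THF–DMPU (4:1), −78 °C; Me3SiCl/Et3N; −78 → 60 °C; aqueous work-up at pH 4
Reagents that add atoms: none
Why: Ireland–Claisen rearrangement: open-transition-state enolisation in THF–DMPU should place the larger ethyl group syn to the enolate oxygen and the slim propynyl group cis to the allylic oxygen (E-ketene acetal 15), which is also the preferred geometry if the enolate equilibrates. The [3,3] shift through the chair with the carbinol methyl equatorial forms C4–C5, sets both quaternary centres by transfer of the carbinol configuration and the two double-bond geometries, and gives the E-propenyl group; silyl ester 16 is hydrolysed on work-up.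

Step 10
Reactants: 17 acid
Product: 18 2-(trimethylsilyl)ethyl (2R,3S,5R,6E)-2,3-diethyl-3-[(1E)-prop-1-en-1-yl]-2-(prop-1-yn-1-yl)-5-[(triethylsilyl)oxy]oct-6-enoate
Conditions: Me3SiCH2CH2OH, PPh3, DIAD, THF, 0 °C → rt
Reagents that add atoms: 2-(trimethylsilyl)ethanol, C[Si](C)(C)CCO
Why: Mitsunobu esterification uses the hindered acid only as an oxygen nucleophile toward the activated primary alcohol, so the congestion at the carboxyl carbon does not matter. The ester can later be cleaved at silicon and not at the neopentyl carbonyl.

Step 11
Reactants: 18 enyne ester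
Product: 20 2-(trimethylsilyl)ethyl (1R,4R,5S,7R,7aR)-4,5-diethyl-1,3-dimethyl-2-oxo-5-[(1E)-prop-1-en-1-yl]-7-[(triethylsilyl)oxy]-2,4,5,6,7,7a-hexahydro-1H-indene-4-carboxylate, via hexacarbonyldicobalt complex 19 (not isolated)
Conditions: Co2(CO)8 (1.1 equiv), CH2Cl2, rt; then n-BuSMe (3.5 equiv), ClCH2CH2Cl, 83 °C
Reagents that add atoms: dicobalt octacarbonyl, O=C=[Co](=C=O)(=C=O)(=C=O)[Co](=C=O)(=C=O)(=C=O)=C=O
Why: Pauson–Khand reaction: Co2(CO)8 (zerovalent cobalt) binds the methylalkyne as complex 19, and the thioether assists loss of one CO so that the C7a=C1 alkene can coordinate and insert into the Co–C3a bond. This insertion forms C3a–C7a and closes the six-membered ring in the exo sense through the C4–C7 tether; migratory insertion of CO and reductive elimination then form C1–C2 and C2–C3 and close the five-membered ring (overall [2+2+1]). The closest known reaction type is the intramolecular Pauson–Khand cyclisation of 1,7-enynes to bicyclo[4.3.0]non-1(9)-en-8-ones, which is helped by geminal substitution in the tether; here two quaternary carbons provide it. C7a is controlled by the C7 silyloxy group together with the quaternary carbons: in the chair-like arrangement of the forming ring OSiEt3 is equatorial and the C4 ethyl and C5 propenyl groups are trans-diaxial, whereas the other chair would place OSiEt3 and the C5 ethyl group 1,3-diaxial, so C7a–H should end cis to the C7 oxygen and to both ethyl groups. C1 is controlled by the alkene geometry: suprafacial addition to the E-propenyl unit puts the C1 methyl trans to the C7a–C7 bond. The step needs chemoselectivity between the two propenyl groups, which is secured because the C5 propenyl is 1,5 to the alkyne and could only close a cyclobutane; the regiochemistry is fixed by the tether.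

Step 12
Reactants: 20 bicyclic enone
Product: 22 2-(trimethylsilyl)ethyl (1R,3R,3aS,4S,5S,7R,7aS)-4,5-diethyl-1,3-dimethyl-2-oxo-5-[(1E)-prop-1-en-1-yl]-7-[(triethylsilyl)oxy]octahydro-1H-indene-4-carboxylate, via lithium enolate 21 (not isolated)
Conditions: Li (3 equiv), NH3/THF, t-BuOH (1 equiv), −78 °C; NH4Cl; then NaOMe (cat.), MeOH, rt
Reagents that add atoms: none
Why: Dissolving-metal conjugate reduction of a tetrasubstituted enone: the C3a carbanion should be protonated to the trans-fused hydrindanone, because the cis-fused alternative would force either C3 or the C7 silyloxy group into a 1,3-diaxial clash with a C5 substituent. Enolate 21 is protonated on quench and methoxide equilibrates C3 to the trans methyl. The isolated propenyl group, the silyl ether and the hindered ester are expected to survive the short exposure.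

Step 13
Reactants: 22 saturated ketone
Product: 23 2-(trimethylsilyl)ethyl 4,5-diethyl-2-hydroxy-1,3-dimethyl-5-[(1E)-prop-1-en-1-yl]-7-[(triethylsilyl)oxy]octahydro-1H-indene-4-carboxylate (C2 epimers; other stereocentres as in 22)
Conditions: NaBH4, MeOH/THF, 0 °C → rt
Reagents that add atoms: none
Why: Borohydride reduction of the only ketone takes C2 out of play so that it cannot compete in the enolisation of step 19. The configuration of the new carbinol centre is not controlled and does not matter, since it is re-oxidised in step 22.

Step 14
Reactants: 23 C2 alcohol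
Product: 24 C2 tert-butyldimethylsilyl ether of 23 (2-[(tert-butyldimethylsilyl)oxy]; other groups and stereocentres as in 23)
Conditions: t-BuMe2SiOTf, 2,6-lutidine, CH2Cl2, 0 °C → rt
Reagents that add atoms: tert-butyldimethylsilyl trifluoromethanesulfonate, CC(C)(C)[Si](C)(C)OS(=O)(=O)C(F)(F)F
Why: Silylation of a hindered secondary alcohol with a silyl triflate. The tert-butyldimethylsilyl ether withstands the conditions that remove the triethylsilyl ether in step 17.

Step 15
Reactants: 24 bis-silyl ether
Product: 26 5-formyl compound (C5–CHO in place of the propenyl group; other groups and stereocentres as in 24), via ozonide 25 (not isolated)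
Conditions: O3, CH2Cl2, −78 °C; PPh3, −78 °C → rt
Reagents that add atoms: ozone, [O-][O+]=O
Why: Ozonolysis with reductive work-up: the E-propenyl group is the only C=C bond in 24. The resulting neopentyl aldehyde has no α-hydrogen and cannot epimerise.

Step 16
Reactants: 26 aldehyde
Product: 27 5-[(E)-2-phenylethenyl] compound (styryl group at C5; other groups and stereocentres as in 24)
Conditions: (EtO)2P(O)CH2Ph, NaH, THF, 0 → 60 °C
Reagents that add atoms: diethyl benzylphosphonate, CCOP(=O)(Cc1ccccc1)OCC
Why: Horner–Wadsworth–Emmons olefination with a benzylphosphonate anion: reversible addition and syn-elimination from the more stable adduct should give the E-styrene. The aldehyde is non-enolisable and the hindered ester is inert.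

Step 17
Reactants: 27 styrene
Product: 28 7-hydroxy compound (C7–OH free; C2 silyl ether and ester retained; stereocentres as in 27)
Conditions: PPTS, MeOH/CH2Cl2, 0 °C → rt
Reagents that add atoms: none
Why: Acid-catalysed methanolysis distinguishes the less hindered triethylsilyl ether from the tert-butyldimethylsilyl ether at C2 and from the silylethyl ester.

Step 18
Reactants: 28 C7 alcohol
Product: 29 7-oxo compound (C7 ketone; other groups and stereocentres as in 28)
Conditions: Dess–Martin periodinane, CH2Cl2, rt
Reagents that add atoms: none
Why: Dess–Martin oxidation under neutral conditions. The trans ring fusion α to the new ketone is the more stable arrangement, so C7a is not at risk.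

Step 19
Reactants: 29 C7 ketone
Product: 31 C6=C7 enol triflate (7-{[(trifluoromethyl)sulfonyl]oxy}-2,3,3a,4,5,7a-hexahydro-1H-indene; other groups and stereocentres as in 29), via potassium enolate 30 (not isolated)
Conditions: KN(SiMe3)2, THF, −78 °C; PhNTf2, −78 → 0 °C
Reagents that add atoms: N-phenylbis(trifluoromethanesulfonimide), O=S(=O)(N(c1ccccc1)S(=O)(=O)C(F)(F)F)C(F)(F)F
Why: Kinetic enolisation with a bulky amide base should remove a proton from the only α-methylene (C6) and not the tertiary ring-fusion hydrogen at C7a. O-Sulfonylation of enolate 30 fixes the C6=C7 regiochemistry, and no other enolisable carbonyl is present.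

Step 20
Reactants: 31 enol triflate
Product: 32 2-(trimethylsilyl)ethyl 2-[(tert-butyldimethylsilyl)oxy]-4,5-diethyl-1,3,7-trimethyl-5-[(E)-2-phenylethenyl]-2,3,3a,4,5,7a-hexahydro-1H-indene-4-carboxylate (stereocentres as in 31)
Conditions: MeMgBr, Fe(acac)3 (5 mol %), THF/NMP, −30 °C
Reagents that add atoms: methylmagnesium bromide, C[Mg]Br
Why: Iron-catalysed cross-coupling of an alkenyl triflate with a methyl Grignard reagent is fast at low temperature, so the hindered ester, the silyl ether and the styrene should not be attacked. The C7 methyl group and the trisubstituted alkene are now complete.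

Step 21
Reactants: 32 protected precursor
Product: 33 4,5-diethyl-2-hydroxy-1,3,7-trimethyl-5-[(E)-2-phenylethenyl]-2,3,3a,4,5,7a-hexahydro-1H-indene-4-carboxylic acid (C2 epimers; other stereocentres as in 34)
Conditions: Bu4NF (excess), THF, rt → 50 °C; aq. NH4Cl
Reagents that add atoms: none
Why: Fluoride cleaves the silylethyl ester by fragmentation at silicon and, on warming, the hindered C2 silyl ether. The carboxylate is formed first, so the later alkoxide cannot lactonise, and no acid touches the two alkenes.

Step 22
Reactants: 33 hydroxy acid
Product: 34 (1R,3R,3aS,4S,5R,7aS)-4,5-diethyl-1,3,7-trimethyl-2-oxo-5-[(E)-2-phenylethenyl]-2,3,3a,4,5,7a-hexahydro-1H-indene-4-carboxylic acid (dinorspiculoic acid A)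
Conditions: Dess–Martin periodinane, CH2Cl2, rt
Reagents that add atoms: none
Why: Dess–Martin oxidation of the secondary alcohol in the presence of the free acid restores the C2 ketone. C1 and C3 keep the trans,trans configuration set in steps 11 and 12, which is also the thermodynamic one.

## Compound list

1 | pent-3-ynoic acid | CC#CCC(=O)O | starting material
2 | iodoethane | CCI | starting material
3 | dilithium 2-(prop-1-yn-1-yl)ethene-1,1-bis(olate) | CC#CC=C([O-])[O-].[Li+].[Li+] | intermediate (not isolated)
4 | (2RS)-2-ethylpent-3-ynoic acid | CC#CC(CC)C(=O)O | intermediate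
5 | (E)-but-2-enal | C/C=C/C=O | starting material
6 | (4R,5E)-hept-5-en-1-yn-4-ol | C#CC[C@@H](O)/C=C/C | intermediate
7 | triethyl{[(4R,5E)-hept-5-en-1-yn-4-yl]oxy}silane | C#CC[C@@H](O[Si](CC)(CC)CC)/C=C/C | intermediate
8 | lithium acetylide of 7 | [Li]C#CC[C@@H](O[Si](CC)(CC)CC)/C=C/C | intermediate (not isolated)
9 | (6R,7E)-6-[(triethylsilyl)oxy]non-7-en-3-yn-2-one | CC(=O)C#CC[C@@H](O[Si](CC)(CC)CC)/C=C/C | intermediate
10 | (2R,6R,7E)-6-[(triethylsilyl)oxy]non-7-en-3-yn-2-ol | C[C@@H](O)C#CC[C@@H](O[Si](CC)(CC)CC)/C=C/C | intermediate
11 | sodium alkenylalanate of 10 (five-membered O–Al–C=C chelate, two 2-methoxyethoxy ligands on aluminium) | C[C@H]1O[Al-](OCCOC)(OCCOC)C(=C1)C[C@@H](O[Si](CC)(CC)CC)/C=C/C.[Na+] | intermediate (not isolated)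
12 | (2R,3Z,6R,7E)-4-iodo-6-[(triethylsilyl)oxy]nona-3,7-dien-2-ol | C[C@@H](O)/C=C(\I)C[C@@H](O[Si](CC)(CC)CC)/C=C/C | intermediate
13 | (2R,3E,6R,7E)-4-ethyl-6-[(triethylsilyl)oxy]nona-3,7-dien-2-ol | C[C@@H](O)/C=C(\CC)C[C@@H](O[Si](CC)(CC)CC)/C=C/C | intermediate
14 | (2R,3E,6R,7E)-4-ethyl-6-[(triethylsilyl)oxy]nona-3,7-dien-2-yl (2RS)-2-ethylpent-3-ynoate | CC#CC(CC)C(=O)O[C@H](C)/C=C(\CC)C[C@@H](O[Si](CC)(CC)CC)/C=C/C | intermediate
15 | (E)-trimethylsilyl ketene acetal of 14 (propynyl cis to the allylic oxygen, ethyl cis to OSiMe3) | CC#C/C(CC)=C(/O[Si](C)(C)C)O[C@H](C)/C=C(\CC)C[C@@H](O[Si](CC)(CC)CC)/C=C/C | intermediate (not isolated)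
16 | trimethylsilyl ester of 17 | CC#C[C@](CC)(C(=O)O[Si](C)(C)C)[C@](CC)(/C=C/C)C[C@@H](O[Si](CC)(CC)CC)/C=C/C | intermediate (not isolated)
17 | (2R,3S,5R,6E)-2,3-diethyl-3-[(1E)-prop-1-en-1-yl]-2-(prop-1-yn-1-yl)-5-[(triethylsilyl)oxy]oct-6-enoic acid | CC#C[C@](CC)(C(=O)O)[C@](CC)(/C=C/C)C[C@@H](O[Si](CC)(CC)CC)/C=C/C | intermediate
18 | 2-(trimethylsilyl)ethyl (2R,3S,5R,6E)-2,3-diethyl-3-[(1E)-prop-1-en-1-yl]-2-(prop-1-yn-1-yl)-5-[(triethylsilyl)oxy]oct-6-enoate | CC#C[C@](CC)(C(=O)OCC[Si](C)(C)C)[C@](CC)(/C=C/C)C[C@@H](O[Si](CC)(CC)CC)/C=C/C | intermediate
19 | μ-alkyne hexacarbonyldicobalt complex of 18 | CC12[Co]3(=C=O)(=C=O)(=C=O)[Co]1(=C=O)(=C=O)(=C=O)C23[C@](CC)(C(=O)OCC[Si](C)(C)C)[C@](CC)(/C=C/C)C[C@@H](O[Si](CC)(CC)CC)/C=C/C | intermediate (not isolated)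
20 | 2-(trimethylsilyl)ethyl (1R,4R,5S,7R,7aR)-4,5-diethyl-1,3-dimethyl-2-oxo-5-[(1E)-prop-1-en-1-yl]-7-[(triethylsilyl)oxy]-2,4,5,6,7,7a-hexahydro-1H-indene-4-carboxylate | CC[C@@]1(/C=C/C)C[C@@H](O[Si](CC)(CC)CC)[C@H]2C(=C(C)C(=O)[C@@H]2C)[C@]1(CC)C(=O)OCC[Si](C)(C)C | intermediate
21 | lithium C2=C3 enolate of 22 | CC[C@@]1(/C=C/C)C[C@@H](O[Si](CC)(CC)CC)[C@H]2[C@@H](C(C)=C(O[Li])[C@@H]2C)[C@]1(CC)C(=O)OCC[Si](C)(C)C | intermediate (not isolated)
22 | 2-(trimethylsilyl)ethyl (1R,3R,3aS,4S,5S,7R,7aS)-4,5-diethyl-1,3-dimethyl-2-oxo-5-[(1E)-prop-1-en-1-yl]-7-[(triethylsilyl)oxy]octahydro-1H-indene-4-carboxylate | CC[C@@]1(/C=C/C)C[C@@H](O[Si](CC)(CC)CC)[C@H]2[C@@H]([C@@H](C)C(=O)[C@@H]2C)[C@]1(CC)C(=O)OCC[Si](C)(C)C | intermediate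
23 | 2-(trimethylsilyl)ethyl 4,5-diethyl-2-hydroxy-1,3-dimethyl-5-[(1E)-prop-1-en-1-yl]-7-[(triethylsilyl)oxy]octahydro-1H-indene-4-carboxylate (C2 epimers; other centres as in 22) | CC[C@@]1(/C=C/C)C[C@@H](O[Si](CC)(CC)CC)[C@H]2[C@@H]([C@@H](C)C(O)[C@@H]2C)[C@]1(CC)C(=O)OCC[Si](C)(C)C | intermediate
24 | 2-O-tert-butyldimethylsilyl ether of 23 | CC[C@@]1(/C=C/C)C[C@@H](O[Si](CC)(CC)CC)[C@H]2[C@@H]([C@@H](C)C(O[Si](C)(C)C(C)(C)C)[C@@H]2C)[C@]1(CC)C(=O)OCC[Si](C)(C)C | intermediate
25 | ozonide of 24 (5-(5-methyl-1,2,4-trioxolan-3-yl) in place of propenyl) | CC[C@@]1(C2OOC(C)O2)C[C@@H](O[Si](CC)(CC)CC)[C@H]3[C@@H]([C@@H](C)C(O[Si](C)(C)C(C)(C)C)[C@@H]3C)[C@]1(CC)C(=O)OCC[Si](C)(C)C | intermediate (not isolated)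
26 | 5-formyl analogue of 24 | CC[C@@]1(C=O)C[C@@H](O[Si](CC)(CC)CC)[C@H]2[C@@H]([C@@H](C)C(O[Si](C)(C)C(C)(C)C)[C@@H]2C)[C@]1(CC)C(=O)OCC[Si](C)(C)C | intermediate
27 | 5-[(E)-2-phenylethenyl] analogue of 24 | CC[C@@]1(/C=C/c2ccccc2)C[C@@H](O[Si](CC)(CC)CC)[C@H]3[C@@H]([C@@H](C)C(O[Si](C)(C)C(C)(C)C)[C@@H]3C)[C@]1(CC)C(=O)OCC[Si](C)(C)C | intermediate
28 | 7-hydroxy compound from 27 (C7–OH free) | CC[C@@]1(/C=C/c2ccccc2)C[C@@H](O)[C@H]3[C@@H]([C@@H](C)C(O[Si](C)(C)C(C)(C)C)[C@@H]3C)[C@]1(CC)C(=O)OCC[Si](C)(C)C | intermediate
29 | 7-oxo compound from 28 | CC[C@@]1(/C=C/c2ccccc2)CC(=O)[C@H]3[C@@H]([C@@H](C)C(O[Si](C)(C)C(C)(C)C)[C@@H]3C)[C@]1(CC)C(=O)OCC[Si](C)(C)C | intermediate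
30 | potassium C6=C7 enolate of 29 | CC[C@@]1(/C=C/c2ccccc2)C=C(O[K])[C@H]3[C@@H]([C@@H](C)C(O[Si](C)(C)C(C)(C)C)[C@@H]3C)[C@]1(CC)C(=O)OCC[Si](C)(C)C | intermediate (not isolated)
31 | C6=C7 enol triflate of 29 | CC[C@@]1(/C=C/c2ccccc2)C=C(OS(=O)(=O)C(F)(F)F)[C@H]3[C@@H]([C@@H](C)C(O[Si](C)(C)C(C)(C)C)[C@@H]3C)[C@]1(CC)C(=O)OCC[Si](C)(C)C | intermediate
32 | 2-(trimethylsilyl)ethyl 2-[(tert-butyldimethylsilyl)oxy]-4,5-diethyl-1,3,7-trimethyl-5-[(E)-2-phenylethenyl]-2,3,3a,4,5,7a-hexahydro-1H-indene-4-carboxylate | CC[C@@]1(/C=C/c2ccccc2)C=C(C)[C@H]3[C@@H]([C@@H](C)C(O[Si](C)(C)C(C)(C)C)[C@@H]3C)[C@]1(CC)C(=O)OCC[Si](C)(C)C | intermediate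
33 | 4,5-diethyl-2-hydroxy-1,3,7-trimethyl-5-[(E)-2-phenylethenyl]-2,3,3a,4,5,7a-hexahydro-1H-indene-4-carboxylic acid (C2 epimers) | CC[C@@]1(/C=C/c2ccccc2)C=C(C)[C@H]3[C@@H]([C@@H](C)C(O)[C@@H]3C)[C@]1(CC)C(=O)O | intermediate
34 | (1R,3R,3aS,4S,5R,7aS)-4,5-diethyl-1,3,7-trimethyl-2-oxo-5-[(E)-2-phenylethenyl]-2,3,3a,4,5,7a-hexahydro-1H-indene-4-carboxylic acid (dinorspiculoic acid A) | CC[C@@]1(/C=C/c2ccccc2)C=C(C)[C@H]2[C@@H]([C@@H](C)C(=O)[C@@H]2C)[C@]1(CC)C(=O)O | target

Total step count: 22. Longest linear sequence: 21 steps (steps 2–22, from 5 to 34); step 1 is a one-step side branch that joins at step 8.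

## Least certain steps

**Step 11 (key step).** The most likely failure is slow insertion of the 1,2-disubstituted, allylically oxygenated alkene into the congested cobalt–alkyne complex, so that decomplexation or decomposition wins. Facial selectivity would also erode if a boat-like arrangement of the tether competes. The fallback replaces the cobalt manifold by an early-metal oxidative cyclisation, which forms the C3a–C7a bond without prior loss of a ligand from an alkyne complex. It sets out from 18: Cp2ZrCl2 and two equivalents of n-BuLi (THF, −78 °C → rt) generate a divalent zirconocene equivalent that should couple alkyne and alkene to the zirconacyclopentene F1. Carbonylation (CO, 1 atm, 0 °C) and iodinolysis would then give 20, where the route is rejoined. The doubly neopentyl ester is expected to be spared by the zirconium reagent.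

**Step 9.** Control over the ketene acetal geometry may be lost, and with it the configuration of C4 relative to C5, because the α-carbon carries two substituents and the enolate is conjugated with the alkyne; a boat-like transition state could add to the erosion. The fallback inverts the pairing of stereochemical elements. It sets out from 9: transfer hydrogenation with the (S,S)-catalyst would give the 2S propargylic alcohol F2. Directed syn-ethylmagnesiation (EtMgBr, Fe(acac)3 cat., THF) would give the (2S,3Z)-allylic alcohol F3, which has the C5 chain, not the ethyl group, cis to the carbinol carbon. Esterification with 4 would give ester F4. Enolisation with LiN(i-Pr)2 in THF alone (closed, lithium-bridged transition state, the slim propynyl group next to the base) and silylation would give the Z-ketene acetal F5. Its [3,3] shift through the mirror-image chair leads to the same acid 17, where the route is rejoined.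

**Step 19.** Proton removal at C7a may compete with removal from the C6 methylene, which is shielded by the quaternary C5. This would give the tetrasubstituted enolate and erase the C7a configuration. The fallback avoids enolate chemistry. It sets out from 29: MeLi/CeCl3 (THF, −78 °C) should add from the equatorial direction, since the axial approach is blocked by the axial styryl group on C5, to give the tertiary alcohol F6 with an axial hydroxyl. Syn-elimination with the Burgess reagent (toluene, 60 °C) can take a ring hydrogen only from C6, because C7a–H is trans to the hydroxyl. This would give 32 directly, where the route is rejoined.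

**Step 16.** Addition of the semi-stabilised phosphonate anion to an aldehyde flanked by two quaternary carbons may be slow, so that retro-addition and incomplete E-selection become problems over long reaction times. The fallback builds the styrene in two C–C bond-forming events. It sets out from 26: Wittig methylenation (Ph3P=CH2, THF) would give the C5-vinyl compound F7. Mizoroki–Heck arylation with iodobenzene (Pd(OAc)2, a divalent palladium precatalyst reduced in the flask to zerovalent palladium, P(o-tol)3, Et3N, DMF, 90 °C) would give 27, where the route is rejoined. Here the E geometry is enforced by syn β-hydride elimination, which has only the benzylic hydrogen to use.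

**Step 1.** The dianion may be ethylated at the γ-carbon or isomerise by proton shifts to allenic or conjugated acids. The fallback moves the alkylation to the ester stage. It sets out from 1 and 13: Steglich esterification would give the unbranched ester F8, and its lithium enolate (LiN(i-Pr)2, THF–DMPU, −78 °C), a softer monoanion, would be ethylated with 2 to give 14, where the route is rejoined.

## Further compounds

F1 | step 11 | zirconacyclopentene from 18 (Cp2Zr bonded to C1 and C3 of the bicyclic skeleton) | CC[C@@]1(/C=C/C)C[C@@H](O[Si](CC)(CC)CC)[C@H]2C(=C(C)[Zr](C3C=CC=C3)(C3C=CC=C3)[C@@H]2C)[C@]1(CC)C(=O)OCC[Si](C)(C)C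
F2 | step 9 | (2S,6R,7E)-6-[(triethylsilyl)oxy]non-7-en-3-yn-2-ol | C[C@H](O)C#CC[C@@H](O[Si](CC)(CC)CC)/C=C/C
F3 | step 9 | (2S,3Z,6R,7E)-4-ethyl-6-[(triethylsilyl)oxy]nona-3,7-dien-2-ol | C[C@H](O)/C=C(/CC)C[C@@H](O[Si](CC)(CC)CC)/C=C/C
F4 | step 9 | (2S,3Z,6R,7E)-4-ethyl-6-[(triethylsilyl)oxy]nona-3,7-dien-2-yl (2RS)-2-ethylpent-3-ynoate | CC#CC(CC)C(=O)O[C@@H](C)/C=C(/CC)C[C@@H](O[Si](CC)(CC)CC)/C=C/C
F5 | step 9 | (Z)-trimethylsilyl ketene acetal of F4 (ethyl cis to the allylic oxygen) | CC#C/C(CC)=C(\O[Si](C)(C)C)O[C@@H](C)/C=C(/CC)C[C@@H](O[Si](CC)(CC)CC)/C=C/C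
F6 | step 19 | 7-hydroxy-7-methyl compound from 29 (axial hydroxyl, equatorial methyl) | CC[C@@]1(/C=C/c2ccccc2)C[C@](C)(O)[C@H]3[C@@H]([C@@H](C)C(O[Si](C)(C)C(C)(C)C)[C@@H]3C)[C@]1(CC)C(=O)OCC[Si](C)(C)C
F7 | step 16 | 5-vinyl analogue of 24 | CC[C@@]1(C=C)C[C@@H](O[Si](CC)(CC)CC)[C@H]2[C@@H]([C@@H](C)C(O[Si](C)(C)C(C)(C)C)[C@@H]2C)[C@]1(CC)C(=O)OCC[Si](C)(C)C
F8 | step 1 | (2R,3E,6R,7E)-4-ethyl-6-[(triethylsilyl)oxy]nona-3,7-dien-2-yl pent-3-ynoate | CC#CCC(=O)O[C@H](C)/C=C(\CC)C[C@@H](O[Si](CC)(CC)CC)/C=C/C
A1 | alternative 1 | cross-conjugated E,E-dienone with vinyl, styryl and isopropenyl arms | CC[C@](C=C)(/C=C/c1ccccc1)[C@@](CC)(C(=O)OC)/C=C(\C)C(=O)/C(C)=C/C(C)=C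
A2 | alternative 1 | all-trans cyclopentanone with vinyl and isopropenyl arms | CC[C@](C=C)(/C=C/c1ccccc1)[C@@](CC)(C(=O)OC)[C@@H]1[C@@H](C)C(=O)[C@H](C)[C@H]1C(C)=C
A3 | alternative 2 | 2-ethoxydiene on a ketal-protected trans-2,5-dimethylcyclopentene | C=C(OCC)C1=C[C@@H](C)C2(OCCO2)[C@@H]1C
A4 | alternative 2 | 2,3-diethylmaleic anhydride | CCC1=C(CC)C(=O)OC1=O
A5 | alternative 2 | tricyclic anhydride enol ether adduct | CC[C@@]12CC(OCC)=C3[C@@H](C)C4(OCCO4)[C@H](C)[C@H]3[C@]1(CC)C(=O)OC2=O
A6 | alternative 3 | Z-alkenyl iodide with a trisubstituted C5 alkene (Heck substrate) | CC/C(=C\Cc1ccccc1)[C@@](CC)(C(=O)OC)[C@@H]1[C@@H](C)C(=O)[C@H](C)[C@H]1/C(C)=C\I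
A7 | alternative 3 | methyl ester of the target | CC[C@@]1(/C=C/c2ccccc2)C=C(C)[C@H]2[C@@H]([C@@H](C)C(=O)[C@@H]2C)[C@]1(CC)C(=O)OC
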